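Count 1.20 incoming ligand per starting complex in ash, against 4 sites on each complex, so incoming ligand is the limiting reagent and covers 30.0% of the sites.

| setting | amber | ochre | grey | blue | ash | larch | alder | oak |
|---|---|---|---|---|---|---|---|---|
| starting complex | 0.40 M | 0.20 M | 0.80 M | 0.40 M | 0.40 M | 0.40 M (in portions, 4, over 3.0 h) | 0.40 M | 0.40 M (fed, over 3.0 h) |
| incoming ligand | 0.48 M | 0.48 M | 0.48 M | 0.48 M | 0.480 M | 0.480 M | 0.480 M (fed, over 3.0 h) | 0.480 M |
| capture agent | 0.40 M | 0.40 M | 0.40 M | 0.80 M | 0.400 M | 0.400 M | 0.400 M | 0.400 M |
| remark | run made earlier | run made earlier | run made earlier | run made earlier | everything together at the start | first portion at the start, last at 3.0 h | all else is in the flask from the start; the feed brings no volume worth counting | all else is in the flask from the start; the feed brings no volume worth counting |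
| time |  |  |  |  | 4.0 h | 4.0 h | 4.0 h | 4.0 h |

| run | time / h | complex with four exchanged / % | trapped intermediate / % | starting complex / % |
|---|---|---|---|---|
| amber | 0.667 | 1 | 0 | 34 |
| amber | 1.33 | 1 | 2 | 24 |
| amber | 2.00 | 0 | 4 | 25 |
| amber | 2.50 | 0 | 2 | 25 |
| ochre | 0.417 | 2 | 0 | 33 |
| ochre | 0.833 | 1 | 1 | 19 |
| ochre | 2.00 | 9 | 6 | 7 |
| ochre | 5.00 | 15 | 19 | 3 |
| grey | 1.33 | 0 | 0 | 53 |
| grey | 2.50 | 1 | 4 | 53 |
| grey | 4.00 | 1 | 3 | 55 |
| grey | 5.00 | 2 | 5 | 52 |
| blue | 0.667 | 1 | 3 | 35 |
| blue | 1.50 | 2 | 4 | 28 |
| blue | 3.00 | 3 | 13 | 26 |
| blue | 5.00 | 0 | 15 | 25 |

(scatter of a reading: 1.5 percentage points)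



- which flask leads in share of complex with four exchanged in complex with four exchanged plus trapped intermediate ("all alike" within 1.5 percentage points) (ash / larch / alder / oak / all alike)
- share of complex with four exchanged in complex with four exchanged plus trapped intermediate at the end, ash
- share of complex with four exchanged in complex with four exchanged plus trapped intermediate at the end, larch
- share of complex with four exchanged in complex with four exchanged plus trapped intermediate at the end, alder
- share of complex with four exchanged in complex with four exchanged plus trapped intermediate at the end, oak

Read amber first, since its charges are those of ash: its starting complex stands at 25% at 2.50 h, and independent sites, the binomial count, give 24.0%, so on this number the count and the reading agree. Now reckon the unread complex with two exchanged in two ways. Independent sites give 26.5%. A ligand balance, supposing exchange halts at two, takes the ligand per complex, subtracts what has left the starting complex, and gives 45.0%. The two part here, so one of them cheats; commit to the balance and let the flask judge.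

From it take the trapping half-life, the time in which capture agent at the ash charge turns half of a standing complex with two exchanged into trapped intermediate. Blue, with twice the capture agent, shows 13% trapped at 3.00 h, which gives 12.2 h. Blue's reading of 15% at 5.00 h gives 17.1 h, so treat the half-life as a reading with scatter. Over 4.0 h the half-life of 12.2 h reckons about 9.15% trapped intermediate in ash, where the forecast carries about 6%.

The forecast names larch as leader, with ash 12%, larch 57%, alder 18% and oak 54%, on the ground that “Larch and oak expose early complex to excess ligand.”

The flask also puts larch first, with ash 13.3%, larch 46.6%, alder 20.2% and oak 43.6%.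

    starting complex + incoming ligand → leaving ligand + complex with one exchanged (k = 0.120 M⁻¹ min⁻¹)
    complex with one exchanged + incoming ligand → leaving ligand + complex with two exchanged (k = 0.130 M⁻¹ min⁻¹)
    complex with two exchanged + incoming ligand → leaving ligand + complex with three exchanged (k = 0.0110 M⁻¹ min⁻¹)
    complex with three exchanged + incoming ligand → leaving ligand + complex with four exchanged (k = 0.510 M⁻¹ min⁻¹)
    complex with two exchanged + capture agent → trapped intermediate (k = 0.00310 M⁻¹ min⁻¹)
    complex with three exchanged → side product (k = 0.00400 min⁻¹)

Ash at 4.00 h holds 31.1% complex with two exchanged and 8.69% trapped intermediate, together 39.8%, which stands nearer the balance than the binomial count. Carried to larch, 12.2 h reckons its 30.8% complex with two exchanged at 4.00 h down to 27.5% by 6.0 h, and larch left that long holds 27.2%. Neither flask is at rest: ash holds 0.0280% of its incoming ligand at 4.00 h, and its complex with four exchanged reads 1.33% then and 1.33% at 40.0 h, while by that time its complex with two exchanged has fallen to 4.39%, its trapped intermediate has climbed to 35.4%, and the share in ash has dropped to 3.62%. In larch, the share falls from 46.6% at 4.00 h to 14.7% at 40.0 h.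

The earlier runs and the new flask are simulated for substances that don't exist; scatter was added.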